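## Retrosynthetic overview
1. The target comes from global desilylation of a (2S)-2-aryl-4-silyloxy-2H-chromene, which is the flavanone masked as its enol silane.
2. Key disconnection C2–C1′: chromone C2 is used as a nickel homoenolate (η3-siloxyallylnickel) and joined to a ring B aryl bromide. Both carbons are electrophiles by nature, and a chiral ligand sets C2.
3. The chromone comes from phloroacetophenone by C-prenylation, regioselective bis-silylation and formylation/cyclodehydration.
4. The bromide comes from 4-bromoresorcinol by O-prenylation, aromatic Claisen rearrangement (prenyl becomes 1,1-dimethylallyl) and silylation.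
5. Ring order: rings A and B are bought as arenes, ring C is closed as the chromone before the coupling, and no ring is formed afterwards.

Assumption: the SMILES is read as the (2S)-flavanone. The sense of induction of the ligand in step 7 must be found by experiment, and its antipode is used if (S,S) gives 2R.

TBS = tert-butyldimethylsilyl; prenyl = 3-methylbut-2-enyl.

## Route

Step 1
Reactants: 1 2,4,6-trihydroxyacetophenone; 2 prenyl bromide
Product: 3 2,4,6-trihydroxy-3-prenylacetophenone
Conditions: KOH (1.0 equiv), H2O, 0 °C to rt, 2 (0.9 equiv)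
Reagents that add atoms: none
Why: This is C-alkylation of the ambident phloroglucinolate (SN2 C-prenylation), in which water shields the phenoxide oxygens by hydrogen bonding so the soft allylic bromide is attacked by ring carbon, and because C3 and C5 of 1 are equivalent only one mono-C-prenyl isomer can form.

Step 2
Reactants: 3 2,4,6-trihydroxy-3-prenylacetophenone
Product: 4 2-hydroxy-3-prenyl-4,6-bis(TBSO)acetophenone
Conditions: TBSCl (2.1 equiv), imidazole (4.5 equiv), DMF, 0 °C to rt
Reagents that add atoms: tert-butyldimethylsilyl chloride, CC(C)(C)[Si](C)(C)Cl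
Why: In this regioselective silyl ether formation the unchelated 4-OH reacts first, then the less hindered chelated 6-OH (flanked by H), and the 2-OH stays free because it is wedged between prenyl and acetyl and locked in the hydrogen bond to the ketone.

Step 3
Reactants: 4 2-hydroxy-3-prenyl-4,6-bis(TBSO)acetophenone
Product: 6 8-prenyl-5,7-bis(TBSO)-4H-chromen-4-one, via lactol 5 (not isolated)
Conditions: LiN(SiMe3)2 (3.2 equiv), THF, −78 °C; HCO2CH2CF3 (1.5 equiv), −78 to −20 °C; 1 M HCl quench; then TsOH·H2O (10 mol %), CH2Cl2, rt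
Reagents that add atoms: 2,2,2-trifluoroethyl formate, O=COCC(F)(F)F
Why: A crossed Claisen condensation (C-formylation of the phenoxide–enolate dianion) followed by acid-catalysed cyclodehydration is the classical chromone synthesis, only the OH next to the prenyl group is free so ring C closes there and fixes prenyl at C8, and the cold non-nucleophilic amide base spares the aryl silyl ethers.

Step 4
Reactants: 7 4-bromoresorcinol; 2 prenyl bromide
Product: 8 2-bromo-5-(prenyloxy)phenol
Conditions: K2CO3 (1.0 equiv), 2 (1.0 equiv), acetone, rt to 50 °C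
Reagents that add atoms: none
Why: In this Williamson ether synthesis with one equivalent each of base and bromide, the less hindered and more nucleophilic phenoxide para to bromine is alkylated in preference to the OH ortho to bromine, as in the known monobenzylation of 7.

Step 5
Reactants: 8 2-bromo-5-(prenyloxy)phenol
Product: 10 4-bromo-6-(2-methylbut-3-en-2-yl)benzene-1,3-diol, via ortho-dienone 9 (not isolated)
Conditions: PhNEt2, 190 °C, sealed tube, Ar, 2–3 h
Reagents that add atoms: none
Why: The aromatic Claisen rearrangement ([3,3]-sigmatropic shift) inverts the prenyl unit to 1,1-dimethylallyl and delivers this bulky group to the open ortho carbon para to the free OH rather than to the carbon between the two oxygens, after which dienone 9 tautomerises to the phenol and its transient stereocentre is lost.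

Step 6
Reactants: 10 4-bromo-6-(2-methylbut-3-en-2-yl)benzene-1,3-diol
Product: 11 1-bromo-2,4-bis(TBSO)-5-(2-methylbut-3-en-2-yl)benzene
Conditions: TBSOTf (2.4 equiv), 2,6-lutidine (3 equiv), CH2Cl2, 0 °C to rt
Reagents that add atoms: tert-butyldimethylsilyl triflate, CC(C)(C)[Si](C)(C)OS(=O)(=O)C(F)(F)F
Why: Silyl ether formation uses the more reactive triflate because one OH sits next to a quaternary carbon, and the lutidine buffer keeps the ortho-allylphenol from acid-catalysed cyclisation to a dihydrobenzofuran.

Step 7 (key step)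
Reactants: 6 8-prenyl-5,7-bis(TBSO)-4H-chromen-4-one; 11 1-bromo-2,4-bis(TBSO)-5-(2-methylbut-3-en-2-yl)benzene
Product: 12 (2S)-2-[2,4-bis(TBSO)-5-(2-methylbut-3-en-2-yl)phenyl]-5,7-bis(TBSO)-8-prenyl-4-(triethylsilyloxy)-2H-chromene
Conditions: NiCl2(dme) (10 mol %), (4S,4′S)-4,4′-di-tert-butyl-2,2′-bioxazoline (12 mol %), Mn powder (3 equiv), Et3SiCl (1.5 equiv), 11 (1.3 equiv), DMF, 30–40 °C, dark; Et3N-buffered work-up
Reagents that add atoms: chlorotriethylsilane, CC[Si](Cl)(CC)CC
Why: Proposed new method: ligated zerovalent nickel adds oxidatively to the chromone/Et3SiCl pair (in effect a 4-siloxybenzopyrylium chloride) to give an η3-(4-triethylsiloxychromen-2-yl)nickel species, a homoenolate equivalent in which the normally electrophilic C2 is metal-bound and nucleophilic; after reduction by Mn it takes up the C–Br carbon of 11 by oxidative addition, and reductive elimination on the nickel-bearing face joins two naturally electrophilic carbons at C2 (the allyl terminus remote from OSi) while the chiral bioxazoline selects the face and sets 2S; the closest known reaction types are nickel-catalysed reductive conjugate arylation of enones with aryl halides and chlorosilanes through siloxyallylnickel intermediates, nickel-catalysed arylation of chromene acetals through benzopyrylium oxidative addition, and enantioselective nickel cross-electrophile couplings with oxazoline ligands.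

Step 8
Reactants: 12 (2S)-2-aryl-4-(triethylsilyloxy)-2H-chromene tetra-TBS ether
Product: 14 AChE-IN-17 (2S)-5,7-dihydroxy-2-[2,4-dihydroxy-5-(2-methylbut-3-en-2-yl)phenyl]-8-prenylchroman-4-one, via tetra-TBS flavanone 13 (not isolated)
Conditions: Et3N·3HF (excess), THF, 0 °C to rt
Reagents that add atoms: none
Why: In this fluoride-mediated desilylation the labile enol silane goes first (to ketone 13) and then the four aryl silyl ethers, the mildly acidic fluoride source keeps the phenols protonated so the retro-oxa-Michael opening of ring C that would racemise C2 is not triggered, both alkenes are untouched, and C2 is not involved so 2S is retained.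

## Compound list
1 | 2,4,6-trihydroxyacetophenone | CC(=O)c1c(O)cc(O)cc1O | starting material
2 | prenyl bromide (1-bromo-3-methylbut-2-ene) | CC(C)=CCBr | starting material
3 | 2,4,6-trihydroxy-3-prenylacetophenone | CC(=O)c1c(O)cc(O)c(CC=C(C)C)c1O | intermediate
4 | 2-hydroxy-3-prenyl-4,6-bis(TBSO)acetophenone | CC(=O)c1c(O)c(CC=C(C)C)c(O[Si](C)(C)C(C)(C)C)cc1O[Si](C)(C)C(C)(C)C | intermediate
5 | 2-hydroxy-8-prenyl-5,7-bis(TBSO)chroman-4-one (lactol, both epimers) | OC1CC(=O)c2c(O[Si](C)(C)C(C)(C)C)cc(O[Si](C)(C)C(C)(C)C)c(CC=C(C)C)c2O1 | intermediate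
6 | 8-prenyl-5,7-bis(TBSO)-4H-chromen-4-one | O=c1ccoc2c(CC=C(C)C)c(O[Si](C)(C)C(C)(C)C)cc(O[Si](C)(C)C(C)(C)C)c12 | intermediate
7 | 4-bromoresorcinol (4-bromobenzene-1,3-diol) | Oc1ccc(Br)c(O)c1 | starting material
8 | 2-bromo-5-(prenyloxy)phenol | CC(C)=CCOc1ccc(Br)c(O)c1 | intermediate
9 | 4-bromo-3-hydroxy-6-(2-methylbut-3-en-2-yl)cyclohexa-2,4-dien-1-one (racemic) | O=C1C=C(O)C(Br)=CC1C(C)(C)C=C | intermediate
10 | 4-bromo-6-(2-methylbut-3-en-2-yl)benzene-1,3-diol | C=CC(C)(C)c1cc(Br)c(O)cc1O | intermediate
11 | 1-bromo-2,4-bis(TBSO)-5-(2-methylbut-3-en-2-yl)benzene | C=CC(C)(C)c1cc(Br)c(O[Si](C)(C)C(C)(C)C)cc1O[Si](C)(C)C(C)(C)C | intermediate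
12 | (2S)-2-[2,4-bis(TBSO)-5-(2-methylbut-3-en-2-yl)phenyl]-5,7-bis(TBSO)-8-prenyl-4-(triethylsilyloxy)-2H-chromene | C=CC(C)(C)c1cc([C@@H]2C=C(O[Si](CC)(CC)CC)c3c(O[Si](C)(C)C(C)(C)C)cc(O[Si](C)(C)C(C)(C)C)c(CC=C(C)C)c3O2)c(O[Si](C)(C)C(C)(C)C)cc1O[Si](C)(C)C(C)(C)C | intermediate
13 | (2S)-2-[2,4-bis(TBSO)-5-(2-methylbut-3-en-2-yl)phenyl]-5,7-bis(TBSO)-8-prenylchroman-4-one | C=CC(C)(C)c1cc([C@@H]2CC(=O)c3c(O[Si](C)(C)C(C)(C)C)cc(O[Si](C)(C)C(C)(C)C)c(CC=C(C)C)c3O2)c(O[Si](C)(C)C(C)(C)C)cc1O[Si](C)(C)C(C)(C)C | intermediate
14 | AChE-IN-17, (2S)-5,7-dihydroxy-2-[2,4-dihydroxy-5-(2-methylbut-3-en-2-yl)phenyl]-8-(3-methylbut-2-enyl)chroman-4-one | C=CC(C)(C)c1cc([C@@H]2CC(=O)c3c(O)cc(O)c(CC=C(C)C)c3O2)c(O)cc1O | target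

## Step count and risks
Total steps: 8. The longest linear sequence is 5 steps, either 1→3→4→6→12→14 or 7→8→10→11→12→14.

**Step 7 (most likely to fail).**
- Risks: the chromone may be too electron-rich to bind zerovalent nickel. The siloxybenzopyrylium may dimerise reductively. The ortho-silyloxy bromide is hindered, and the peri 5-OTBS crowds O4. The ee is unknown.
- Fallback: this sets out from 11 and 6 and reverses the roles of the partners. Miyaura borylation of 11 (B2pin2, PdCl2(dppf), KOAc, dioxane, 80 °C) gives the aryl pinacol boronate F1. F1 is added to 6 by a rhodium-catalysed asymmetric 1,4-addition of Hayashi–Miyaura type ([RhCl(C2H4)2]2, chiral bicyclooctadiene ligand, minimal aqueous K3PO4, toluene/H2O, 60 °C). This gives the ketone directly and comes back to the route at 13, which is desilylated as in step 8.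

**Step 5 (together with the selectivity of step 4).**
- Risks: attack at the carbon between the oxygens, abnormal Claisen products, deprenylation, or cyclisation to a dihydrobenzofuran at 190 °C.
- Fallback: this sets out from 7 and avoids any sigmatropic step. Bromination (NBS, MeCN, 0 °C) gives 4,6-dibromoresorcinol F2. Silylation (TBSCl, imidazole, DMF) gives its bis-TBS ether F3, whose two bromides are equivalent. One branched-selective (γ) Suzuki–Miyaura allylation follows, with 3-methylbut-2-enylboronic acid pinacol ester (Pd(OAc)2, dialkylbiarylphosphine, aqueous K3PO4, THF, 40 °C, F3 in excess). This installs the 1,1-dimethylallyl group and comes back at 11.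

**Step 2.**
- Risk: if silylation does not discriminate between the 2-OH and the 6-OH, ring C closes on the wrong side and the 6-prenyl series results.
- Fallback: this sets out from 1 and introduces prenyl after ring C. Bis-silylation of symmetric 1 gives 2-hydroxy-4,6-bis(TBSO)acetophenone F4 without ambiguity. The formylation and dehydration of step 3 then lead through lactol F5 to 5,7-bis(TBSO)chromone F6. NIS (DMF, rt) iodinates the less crowded C8 to give the 8-iodochromone F7. Stille coupling with tributyl(3-methylbut-2-enyl)stannane (Pd(PPh3)4, DMF, 90 °C) gives the linear prenyl product and comes back at 6.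

## Further compounds
F1 | step 7 | 2-[2,4-bis(TBSO)-5-(2-methylbut-3-en-2-yl)phenyl]-4,4,5,5-tetramethyl-1,3,2-dioxaborolane | C=CC(C)(C)c1cc(B2OC(C)(C)C(C)(C)O2)c(O[Si](C)(C)C(C)(C)C)cc1O[Si](C)(C)C(C)(C)C
F2 | step 5 | 4,6-dibromobenzene-1,3-diol | Oc1cc(O)c(Br)cc1Br
F3 | step 5 | 1,5-dibromo-2,4-bis(TBSO)benzene | CC(C)(C)[Si](C)(C)Oc1cc(O[Si](C)(C)C(C)(C)C)c(Br)cc1Br
F4 | step 2 | 2-hydroxy-4,6-bis(TBSO)acetophenone | CC(=O)c1c(O)cc(O[Si](C)(C)C(C)(C)C)cc1O[Si](C)(C)C(C)(C)C
F5 | step 2 | 2-hydroxy-5,7-bis(TBSO)chroman-4-one | OC1CC(=O)c2c(O[Si](C)(C)C(C)(C)C)cc(O[Si](C)(C)C(C)(C)C)cc2O1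
F6 | step 2 | 5,7-bis(TBSO)-4H-chromen-4-one | O=c1ccoc2cc(O[Si](C)(C)C(C)(C)C)cc(O[Si](C)(C)C(C)(C)C)c12
F7 | step 2 | 8-iodo-5,7-bis(TBSO)-4H-chromen-4-one | O=c1ccoc2c(I)c(O[Si](C)(C)C(C)(C)C)cc(O[Si](C)(C)C(C)(C)C)c12
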